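The constants that carry these flasks are the apparent first-order constant of E loss, read from the early readings, and the ratio of the charges.

| flask | E | G | Q | temperature | remark | time |
|---|---|---|---|---|---|---|
| Wednesday's | 20 mM | 12 mM | 0.13 mM | 105 °C | run made earlier |  |
| Thursday's | 20 mM | 12 mM | 0.52 mM | 116 °C | run made earlier |  |
| Friday's | 31 mM | 12 mM | 0.40 mM | 105 °C | run made earlier |  |
| dawn | 40 mM | 12.0 mM | 0.100 mM | 110 °C |  | 2.0 h |
| spring | 20 mM | 12.0 mM | 0.400 mM | 110 °C |  | 2.0 h |

- Wednesday's (time / min: L / %, E / %): 6.00: 3.5, 96.2; 10.0: 4.6, 94.5; 15.0: 8.1, 92.5; 25.0: 11.9, 87.0; 40.0: 17.3, 79.4; 60.0: 20.6, 72.8; 80.0: 24.0, 66.4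
- Thursday's (time / min: L / %, E / %): 5.00: 5.4, 94.7; 12.0: 11.1, 87.4; 25.0: 18.0, 76.0; 40.0: 22.7, 67.6; 50.0: 25.0, 62.4; 60.0: 28.2, 58.4; 80.0: 29.3, 50.9
- Friday's (time / min: L / %, E / %): 6.00: 3.2, 96.2; 12.0: 6.4, 92.8; 25.0: 11.7, 86.2; 40.0: 16.3, 81.6; 80.0: 21.9, 70.6

(each reading ± 0.5 percentage points)

- which of the two ends with the higher amount of L, in percent of the E charged ("neither" if they lie within 2 percentage points) (dawn / spring / neither)
- L at the end, in percent of the E charged, dawn
- L at the end, in percent of the E charged, spring



Wednesday's run has E at 87.0% of its charge after 25.0 min, so its constant is 0.00557 /min. Friday's run, with more E and more Q at the same temperature and G, gives 0.00594 /min, though those two changes are confounded. We therefore freeze the constant and let it ignore the E charge. Thursday's run gives 0.0110 /min, and interpolating the logarithm to 110 °C gives 0.00758 /min for both flasks, which is a mean slope of the E curve over its first 25.0 min, not its slope at the start.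

In dawn the ceiling is 30.0%: the ceiling is G charged over E charged, the fraction of charged E that G, as limiting reagent, can convert at one G per E. At the frozen constant, dawn meets it at a knee near 47.0 min, well before its end at 2.0 h, so E should level at 70.0%. L should peak near 21.0%, using the L share of converted E in Thursday's reading at 40.0 min. It should then sink to 17.9%, using the share 59.7% in Thursday's last reading.

Spring has Thursday's E and G, so we scale its time: 2.0 h at 110 °C equals 82.9 min at 116 °C, beside Thursday's last reading at 80.0 min. Spring should thus stand near E 50.9% and L 29.3%, its conversion 49.1% lying below its ceiling 60.0%.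

The forecast gives 18% for dawn and 27% for spring, so spring, with the ground: “Dawn has G at only 30% of E, which caps L”. Our spring figure stands above its figure.

The flasks give 17.2% for dawn and 30.1% for spring, so spring ends higher, as the forecast said.

    E + G → L, rate k1*[E]*[G]^0.5 (k = 0.00130 /M^0.5/s, Ea = 77.0 kJ/mol)
    L ⇌ X (K = 0.790, k = 2.80 × 10⁻⁴ /s, Ea = 120 kJ/mol, ΔH = −16.0 kJ/mol)
    G + Q → Z (k = 0.200 /M/s, Ea = 72.0 kJ/mol)
    (constants at 110 °C)

Dawn's conversion stopped at 29.8% against its ceiling 30.0%, with G at 0% of its charge. The repeat of spring at 135 °C also ended with G at 0%, at a conversion of 58.0% under the ceiling 60.0%, and with L at 36.7%. In spring itself, at 0.633 h, the half-life of E by the step to L is 1.8 h, longer than the 0.69 h of L by the forward step to X. Yet L is then made 2.38 times faster than it is used up, each step taken net, and at the asked time still 1.59 times faster.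

The data are calculated on assumed constants; the scatter is artificial.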